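The chromone is disconnected at the O1–C2 bond of pyranone ring C: a 2-alkyl-4-pyranone is a 3-acyl-4-hydroxy-2-pyranone minus CO2. The precursor is therefore a 3-(3-arylpropanoyl)-4-hydroxy-6,7-dimethoxycoumarin whose side-chain phenol is masked as an acetate, built from 3,4-dimethoxyphenol, Meldrum's acid and dihydroisoferulic acid. In one acidic operation the lactone opens, its carbonyl carbon departs as CO2, and the liberated phenol oxygen closes onto the side-chain ketone to form O1–C2. Coumarin atoms C3 and C4 are retained as chromone C3 and C4, and the former acyl carbon becomes C2. The acetate falls off in the same pot, so the target results directly.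

Key step: step 4

Remark on the structures: the 6,7-dimethoxy pattern of the coumarin and the 3-hydroxy-4-methoxyphenyl unit were checked atom by atom against the target and need no correction. The acetate is kept as the phenol mask because it should survive the acylation and is lost under the acid of the key step.

Assumption: in step 4 the aryl acetate is taken to hydrolyse before the lactone opens; the reverse order would converge on the same diketone and the same product.

Step 1
Reactants: 1 3,4-dimethoxyphenol; 2 Meldrum's acid (2,2-dimethyl-1,3-dioxane-4,6-dione)
Product: 4 4-hydroxy-6,7-dimethoxycoumarin, via aryl hydrogen malonate 3 (not isolated)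
Conditions: neat, 95 °C (acetone distils off); then P2O5 in MeSO3H, 70 °C; ice-water quench
Reagents that add atoms: none
Why: Phenolysis of Meldrum's acid expels acetone to give the malonic half-ester, whose free carboxyl is activated by P2O5/MeSO3H for an intramolecular Friedel–Crafts acylation at the ring position ortho to the ester oxygen and para to the 3-methoxy group (the other ortho site is flanked by two oxygen substituents), which fixes the 6,7-dimethoxy pattern.

Step 2
Reactants: 5 3-(3-hydroxy-4-methoxyphenyl)propanoic acid
Product: 6 3-(3-acetoxy-4-methoxyphenyl)propanoic acid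
Conditions: Ac2O, pyridine, rt; then H2O, dilute HCl work-up
Reagents that add atoms: acetic anhydride, CC(=O)OC(C)=O
Why: Routine O-acetylation of a phenol, with the aqueous acidic work-up returning the carboxyl group as the free acid; the acetate keeps the phenol from being acylated in step 3 and is removable by the acid of step 4.

Step 3
Reactants: 4 4-hydroxy-6,7-dimethoxycoumarin; 6 3-(3-acetoxy-4-methoxyphenyl)propanoic acid
Product: 8 3-[3-(3-acetoxy-4-methoxyphenyl)propanoyl]-4-hydroxy-6,7-dimethoxycoumarin, via coumarin-4-yl enol ester 7 (not isolated)
Conditions: N,N'-dicyclohexylcarbodiimide (DCC), 4-(dimethylamino)pyridine (DMAP, 1.5 equiv), CH2Cl2, 0 °C to rt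
Reagents that add atoms: none
Why: Steglich-type activation first gives the 4-acyloxycoumarin, which DMAP converts by a Fries-type O-to-C acyl shift (acylpyridinium/enolate ion pair) into the more stable, internally hydrogen-bonded 3-acyl-4-hydroxycoumarin, a C-acylation established for 4-hydroxycoumarins and 4-hydroxy-2-pyranones.

Step 4
Reactants: 8 3-[3-(3-acetoxy-4-methoxyphenyl)propanoyl]-4-hydroxy-6,7-dimethoxycoumarin
Product: 13 2-[2-(3-hydroxy-4-methoxyphenyl)ethyl]-6,7-dimethoxychromone, via free phenol acylcoumarin 9 (not isolated), via diketo acid 10 (not isolated), via aryl diketone 11 (not isolated), via hemiketal 12 (not isolated)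
Conditions: conc. aq. HCl/AcOH (1:2 v/v), reflux
Reagents that add atoms: none
Why: Aqueous acid first hydrolyses the aryl acetate and the lactone C2–O1 bond, the resulting diketo acid 10 (a carboxyl flanked by two ketones) decarboxylates through the usual cyclic enol pathway, and the phenol oxygen of diketone 11 adds to the aliphatic ketone to give hemiketal 12, which dehydrates to the conjugated 4-pyranone. The closest known reaction type is the acid-promoted hydrolysis, decarboxylation and recyclisation of 3-acyl-4-hydroxy-2-pyranones and 3-acyl-4-hydroxycoumarins to 4-pyranones and 2-alkylchromones, whose last stage is the same cyclodehydration that follows a Baker–Venkataraman rearrangement. Ring C is closed by a 6-exo-trig attack of the phenol oxygen on the side-chain carbonyl carbon, which creates the O1–C2 bond. No stereocentre is created in the product, since the sp3 centres of 10 and 12 are destroyed by decarboxylation and dehydration. The selectivity required is closure onto the side-chain ketone and not back onto a carboxyl group, and it is secured because the only carboxyl group leaves irreversibly as CO2, after which the phenol can reach only the aliphatic ketone in a six-membered mode (the aryl ketone would give a four-membered ring). HCl should leave the three aryl methyl ethers untouched, and the acetate is removed in the same pot.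

Compound list
1 | 3,4-dimethoxyphenol | COc1ccc(O)cc1OC | starting material
2 | Meldrum's acid (2,2-dimethyl-1,3-dioxane-4,6-dione) | CC1(C)OC(=O)CC(=O)O1 | starting material
3 | 3-(3,4-dimethoxyphenoxy)-3-oxopropanoic acid (aryl hydrogen malonate; transient) | COc1ccc(OC(=O)CC(=O)O)cc1OC | intermediate
4 | 4-hydroxy-6,7-dimethoxycoumarin | COc1cc2oc(=O)cc(O)c2cc1OC | intermediate
5 | 3-(3-hydroxy-4-methoxyphenyl)propanoic acid (dihydroisoferulic acid) | COc1ccc(CCC(=O)O)cc1O | starting material
6 | 3-(3-acetoxy-4-methoxyphenyl)propanoic acid | COc1ccc(CCC(=O)O)cc1OC(C)=O | intermediate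
7 | 6,7-dimethoxy-2-oxo-2H-chromen-4-yl 3-(3-acetoxy-4-methoxyphenyl)propanoate (enol ester; transient) | COc1ccc(CCC(=O)Oc2cc(=O)oc3cc(OC)c(OC)cc23)cc1OC(C)=O | intermediate
8 | 3-[3-(3-acetoxy-4-methoxyphenyl)propanoyl]-4-hydroxy-6,7-dimethoxycoumarin | COc1ccc(CCC(=O)c2c(O)c3cc(OC)c(OC)cc3oc2=O)cc1OC(C)=O | intermediate
9 | 4-hydroxy-3-[3-(3-hydroxy-4-methoxyphenyl)propanoyl]-6,7-dimethoxycoumarin (transient) | COc1ccc(CCC(=O)c2c(O)c3cc(OC)c(OC)cc3oc2=O)cc1O | intermediate
10 | 2-(2-hydroxy-4,5-dimethoxybenzoyl)-5-(3-hydroxy-4-methoxyphenyl)-3-oxopentanoic acid (racemic, enolisable centre; transient) | COc1ccc(CCC(=O)C(C(=O)O)C(=O)c2cc(OC)c(OC)cc2O)cc1O | intermediate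
11 | 1-(2-hydroxy-4,5-dimethoxyphenyl)-5-(3-hydroxy-4-methoxyphenyl)pentane-1,3-dione (transient) | COc1ccc(CCC(=O)CC(=O)c2cc(OC)c(OC)cc2O)cc1O | intermediate
12 | 2-hydroxy-2-[2-(3-hydroxy-4-methoxyphenyl)ethyl]-6,7-dimethoxychroman-4-one (racemic; transient) | COc1ccc(CCC2(O)CC(=O)c3cc(OC)c(OC)cc3O2)cc1O | intermediate
13 | 2-[2-(3-hydroxy-4-methoxyphenyl)ethyl]-6,7-dimethoxychromone | COc1ccc(CCc2cc(=O)c3cc(OC)c(OC)cc3o2)cc1O | target

Total step count: 4. Longest linear sequence: 3 steps (steps 1, 3, 4 from compound 1, or steps 2, 3, 4 from compound 5).

Steps most likely to fail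

1. Step 4. Acid-induced loss of the whole 3-acyl side chain (a retro-Claisen-type deacylation back to 4) may outrun lactone opening, or the chelated acylcoumarin may resist hydrolysis so that the sequence stalls. The fallback builds the open-chain diketone by a Claisen condensation and avoids the coumarin. It sets out from 1 and 5 and comes back to the route at 11. Compound 1 should be C-acetylated ortho to the hydroxyl group (AcOH, BF3·OEt2, 90 °C; Friedel–Crafts acylation para to the 3-methoxy group) to give 1-(2-hydroxy-4,5-dimethoxyphenyl)ethanone F1. Compound 5 should be converted by Fischer esterification (MeOH, catalytic H2SO4, reflux) into methyl 3-(3-hydroxy-4-methoxyphenyl)propanoate F2. Condensation of the enolate of F1 with F2 (excess NaH, enough to deprotonate both phenols as well, THF, reflux; acidic work-up) should give diketone 11, now isolated. Brief warming of 11 in HCl/AcOH should then close ring C through 12 to the target 13.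

2. Step 3. The acylation may stop at the O-acyl stage, the carbodiimide adduct may rearrange to an N-acylurea, or DMAP may shuttle the acetyl group from the aryl acetate onto the coumarin. The fallback forms the side-chain C–C bond by an aldol condensation and needs no phenol protection. It sets out from 4 and comes back to the route at 9. Compound 4 should be C-acetylated (AcOH, POCl3, reflux) to 3-acetyl-4-hydroxy-6,7-dimethoxycoumarin F3. Piperidine-catalysed aldol condensation of F3 with commercially available isovanillin (3-hydroxy-4-methoxybenzaldehyde, COc1ccc(C=O)cc1O) in refluxing CHCl3 should give 4-hydroxy-3-[(2E)-3-(3-hydroxy-4-methoxyphenyl)prop-2-enoyl]-6,7-dimethoxycoumarin F4. Hydrogenation of the enone double bond (H2, Pd/C, EtOAc/THF, rt) should deliver 9, here isolated, which is then submitted to the conditions of step 4.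

3. Step 1. Phenolysis of Meldrum's acid may be incomplete, the half-ester may decarboxylate or be cleaved before ring closure, or the electron-rich ring may be sulfonylated or degraded in the sulfonic acid medium. The fallback replaces the two-stage half-ester/strong-acid sequence by a Lewis-acid-mediated condensation with free malonic acid, which passes through no aryl malonate and uses no sulfonic acid. It sets out from 1 and comes back to the route at 4. Compound 1 and malonic acid (OC(=O)CC(=O)O) should be heated with anhydrous ZnCl2 in POCl3 at 60–70 °C, where C-acylation and lactonisation should give 4 directly. No new isolated compound arises.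

Further compounds
F1 | step 4 | 1-(2-hydroxy-4,5-dimethoxyphenyl)ethanone | COc1cc(O)c(C(C)=O)cc1OC
F2 | step 4 | methyl 3-(3-hydroxy-4-methoxyphenyl)propanoate | COC(=O)CCc1ccc(OC)c(O)c1
F3 | step 3 | 3-acetyl-4-hydroxy-6,7-dimethoxycoumarin | COc1cc2oc(=O)c(C(C)=O)c(O)c2cc1OC
F4 | step 3 | 4-hydroxy-3-[(2E)-3-(3-hydroxy-4-methoxyphenyl)prop-2-enoyl]-6,7-dimethoxycoumarin | COc1ccc(/C=C/C(=O)c2c(O)c3cc(OC)c(OC)cc3oc2=O)cc1O
F0 | step 1 | none | none
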